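**Retrosynthetic overview**

1. Only the pyranone ring (ring C) has to be built. It is closed last, at C4–C4a, by intramolecular acylation of the open-chain acid 6 with its own carboxyl carbon; the two benzyl ethers are removed in the same flask, so the key step ends at target 9.
2. Enabling feature: C4a is a phloroglucinol carbon of ring A (ortho to O1, ortho/para to the C5 and C7 oxygens). In the 3,5-dioxygenated aryl ether of 6 it is homotopic with the other carbon ortho to O1 (the later C8), so only one constitution can form and a mixed anhydride is electrophile enough.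
3. Acid 6 comes from hydroxy ester 3 by saponification and O-hexanoylation.
4. Ester 3 comes from the O1–C2 disconnection: SN2 opening of trans-glycidate 1 at its benzylic carbon by phenol 2 sets C2 and C3 in one event.
5. Ring order: A and B are bought; C is formed in step 4.

Key step: step 4

Remark: methyl (2R,3S)-3-phenylglycidate and 3,5-bis(benzyloxy)phenol are taken as catalogue compounds. The glycidate is otherwise two routine steps from methyl cinnamate (asymmetric dihydroxylation to the (2R,3S)-diol, then diol-to-epoxide closure with net retention).

**Route**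

Step 1
Reactants: 1 methyl (2R,3S)-3-phenylglycidate; 2 3,5-bis(benzyloxy)phenol
Product: 3 methyl (2R,3R)-3-[3,5-bis(benzyloxy)phenoxy]-2-hydroxy-3-phenylpropanoate
Conditions: Cs2CO3 (0.3 equiv), DMF, 60 °C
Reagents that add atoms: none
Why: Base-catalysed SN2 opening of a trans-3-arylglycidic ester by a phenoxide should go to the benzylic C3 (the usual site for 3-arylglycidates; C2 next to the ester is the poorer one) with inversion there and retention at C2, so the (2R,3S)-epoxide gives the (2R,3R) aryloxy alcohol and both stereocentres of the target and the O1–C2 ether bond are set at once.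

Step 2
Reactants: 3 methyl (2R,3R)-3-[3,5-bis(benzyloxy)phenoxy]-2-hydroxy-3-phenylpropanoate
Product: 4 (2R,3R)-3-[3,5-bis(benzyloxy)phenoxy]-2-hydroxy-3-phenylpropanoic acid
Conditions: LiOH·H2O, THF/H2O (3:1), 0 °C → rt; then 1 M HCl to pH 2–3
Reagents that add atoms: lithium hydroxide, [Li+].[OH-]
Why: Ester saponification (BAc2) at low temperature should leave both stereocentres untouched, since the α-hydroxy carboxylate is not enolised and the aryl and benzyl ethers are inert to hydroxide.

Step 3
Reactants: 4 (2R,3R)-3-[3,5-bis(benzyloxy)phenoxy]-2-hydroxy-3-phenylpropanoic acid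
Product: 6 (2R,3R)-3-[3,5-bis(benzyloxy)phenoxy]-2-(hexanoyloxy)-3-phenylpropanoic acid, via hexanoic mixed anhydride 5 (not isolated)
Conditions: hexanoyl chloride (2.5 equiv), pyridine, CH2Cl2, 0 °C → rt; then H2O/THF, rt; dil. HCl work-up
Reagents that add atoms: hexanoyl chloride, CCCCCC(=O)Cl; water, O
Why: Acid chloride/pyridine O-acylation of the secondary alcohol also acylates the carboxyl group to mixed anhydride 5, which aqueous pyridine should hydrolyse selectively because an anhydride is far more labile than the new ester; no bond to a stereocentre is broken.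

Step 4
Reactants: 6 (2R,3R)-3-[3,5-bis(benzyloxy)phenoxy]-2-(hexanoyloxy)-3-phenylpropanoic acid
Product: 9 (2R,3R)-5,7-dihydroxy-4-oxo-2-phenylchroman-3-yl hexanoate, via acyl trifluoroacetate 7 (not isolated), via dibenzyl chromanone hexanoate 8 (not isolated)
Conditions: TFAA (1.5 equiv), CH2Cl2 (0.02 M), 0 °C → rt; then C6HMe5 (8 equiv), BCl3 (6 equiv), −78 → −40 °C; MeOH quench
Reagents that add atoms: none
Why: TFAA turns the acid into acyl trifluoroacetate 7, whose acyl carbon is attacked by the ring carbon ortho to the ether oxygen (electrophilic aromatic substitution with loss of trifluoroacetate and a proton) to give chromanone 8; BCl3 then binds the two benzyl ether oxygens and hands the benzyl groups to pentamethylbenzene, and the methanol quench should release 9. Both events are established reaction types run in one flask: mixed-anhydride Friedel–Crafts cycloacylation of 3-aryloxy(-3-phenyl)propanoic acids to chroman-4-ones and flavanones, and BCl3/pentamethylbenzene debenzylation of aryl benzyl ethers. The pyranone ring closes in the 6-exo-trig mode at the acyl carbon. No stereocentre is created: C2 and C3 come from step 1 and should not be at risk under base-free conditions at or below room temperature (no ketene, no enolate), and the trans-diequatorial arrangement they give is also the thermodynamically preferred one. Regiochemistry is degenerate because the two carbons ortho to O1 are homotopic and the third activated ring carbon cannot be reached by the three-atom tether; the acyl trifluoroacetate is far more electrophilic than the hexanoate, pentamethylbenzene intercepts benzyl cations before they can alkylate C6 or C8, and after ring closure the C2–O1 oxygen is a vinylogous ester oxygen that BCl3 should not cleave.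

**Compound list**

1 | methyl (2R,3S)-3-phenyloxirane-2-carboxylate (methyl (2R,3S)-3-phenylglycidate, trans) | COC(=O)[C@@H]1O[C@H]1c1ccccc1 | starting material
2 | 3,5-bis(benzyloxy)phenol | Oc1cc(OCc2ccccc2)cc(OCc2ccccc2)c1 | starting material
3 | methyl (2R,3R)-3-[3,5-bis(benzyloxy)phenoxy]-2-hydroxy-3-phenylpropanoate | COC(=O)[C@H](O)[C@H](Oc1cc(OCc2ccccc2)cc(OCc2ccccc2)c1)c1ccccc1 | intermediate
4 | (2R,3R)-3-[3,5-bis(benzyloxy)phenoxy]-2-hydroxy-3-phenylpropanoic acid | OC(=O)[C@H](O)[C@H](Oc1cc(OCc2ccccc2)cc(OCc2ccccc2)c1)c1ccccc1 | intermediate
5 | hexanoic (2R,3R)-3-[3,5-bis(benzyloxy)phenoxy]-2-(hexanoyloxy)-3-phenylpropanoic anhydride (not isolated) | CCCCCC(=O)OC(=O)[C@H](OC(=O)CCCCC)[C@H](Oc1cc(OCc2ccccc2)cc(OCc2ccccc2)c1)c1ccccc1 | intermediate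
6 | (2R,3R)-3-[3,5-bis(benzyloxy)phenoxy]-2-(hexanoyloxy)-3-phenylpropanoic acid | CCCCCC(=O)O[C@@H](C(=O)O)[C@H](Oc1cc(OCc2ccccc2)cc(OCc2ccccc2)c1)c1ccccc1 | intermediate
7 | (2R,3R)-3-[3,5-bis(benzyloxy)phenoxy]-2-(hexanoyloxy)-3-phenylpropanoic trifluoroacetic anhydride (not isolated) | CCCCCC(=O)O[C@@H](C(=O)OC(=O)C(F)(F)F)[C@H](Oc1cc(OCc2ccccc2)cc(OCc2ccccc2)c1)c1ccccc1 | intermediate
8 | (2R,3R)-5,7-bis(benzyloxy)-4-oxo-2-phenylchroman-3-yl hexanoate (not isolated) | CCCCCC(=O)O[C@H]1C(=O)c2c(OCc3ccccc3)cc(OCc3ccccc3)cc2O[C@@H]1c1ccccc1 | intermediate
9 | (2R,3R)-5,7-dihydroxy-4-oxo-2-phenylchroman-3-yl hexanoate | CCCCCC(=O)O[C@H]1C(=O)c2c(O)cc(O)cc2O[C@@H]1c1ccccc1 | target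

**Step count and risks**

Total steps: 4. Longest linear sequence: 4 steps (1 → 3 → 4 → 6 → 9).

Step 4 (key step). The processes that may go wrong are incomplete or intermolecular acylation in the mixed-anhydride stage, and benzyl transfer to ring carbons or ester cleavage during the Lewis-acid unmasking. The fallback reverses the order of the two events and closes the ring on the free phloroglucinol ether. It sets out from 6: hydrogenolysis (H2, Pd/C, EtOAc, rt, stopped after two equivalents of hydrogen so that the C–O bond at the benzylic stereocentre is spared) should give (2R,3R)-3-(3,5-dihydroxyphenoxy)-2-(hexanoyloxy)-3-phenylpropanoic acid F1. This is then cyclised in BF3·OEt2 at 40–50 °C with aqueous NaOAc work-up, the classical conditions for C-acylation of unprotected phloroglucinols by carboxylic acids. The fallback comes back to the route at 9.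

Step 1. The processes that may go wrong are leakage of the phenoxide to C2, transesterification of the methyl ester by the phenoxide, and oligomerisation through the product alkoxide. The fallback removes the ester before the opening. It sets out from 1: saponification (KOH, EtOH, 0 °C) should give potassium (2R,3S)-3-phenylglycidate F2. This salt is opened by the potassium salt of 2 in water/dioxane at 70–80 °C; the carboxylate cannot be transesterified and directs attack to C3, as in the known aminolysis of glycidate salts. Acidification returns the route at 4, so step 2 is bypassed.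

Step 3. The process that may go wrong is loss of integrity at the α-carbon of the transient mixed anhydride 5 (ketene formation or β-elimination of the aryloxide under base), together with ester oligomers formed when 5 acylates the hydroxyl of another molecule. The fallback acylates while the carboxyl group is still an ester. It sets out from 3: hexanoyl chloride, pyridine and catalytic DMAP in CH2Cl2 should give methyl (2R,3R)-3-[3,5-bis(benzyloxy)phenoxy]-2-(hexanoyloxy)-3-phenylpropanoate F3. The methyl ester is then cleaved by SN2 dealkylation (LiI, EtOAc, reflux, then dilute acid), which should not touch the secondary hexanoate. The fallback comes back at 6, so steps 2 and 3 are bypassed.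

**Further compounds**

F1 | step 4 | (2R,3R)-3-(3,5-dihydroxyphenoxy)-2-(hexanoyloxy)-3-phenylpropanoic acid | CCCCCC(=O)O[C@@H](C(=O)O)[C@H](Oc1cc(O)cc(O)c1)c1ccccc1
F2 | step 1 | potassium (2R,3S)-3-phenyloxirane-2-carboxylate | [K+].[O-]C(=O)[C@@H]1O[C@H]1c1ccccc1
F3 | step 3 | methyl (2R,3R)-3-[3,5-bis(benzyloxy)phenoxy]-2-(hexanoyloxy)-3-phenylpropanoate | CCCCCC(=O)O[C@@H](C(=O)OC)[C@H](Oc1cc(OCc2ccccc2)cc(OCc2ccccc2)c1)c1ccccc1
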